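**Retrosynthetic overview**
1. The target is (1R,7S,8R,10S)-11-acetoxy-8-propanoyloxyguai-4-en-3-one. Both esters go on last, onto the cis-8,11-diol 14; the C8 oxygen comes from a C8–SiMe2Ph group (oxidation with retention) and the cis C7/C8 pair from syn-hydrogenation of a C7=C8 alkene.
2. The seven-membered ring is made in one rhodium-catalysed (5+2) cycloaddition that forms C6–C7 and C8–C9, inserting the two alkyne carbons of silyl ynone 8 between the alkene terminus and the cyclopropane CH2 of vinylcyclopropane 5.
3. Enabling feature: in 5 the cyclopropane C1–C9–C10 is spiro-fused at C1 of ring A, next to the exocyclic C5=C6 methylene, so the vinylcyclopropane is locked s-cis. Cleaving C1–C9 turns the spiro[2.4]heptane into the fused 5–7 skeleton, and ring A is carried as a 3-ethoxy diene that becomes the C4=C5 enone on hydrolysis.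
4. C9, C10, C14 and the C10 stereocentre come from (R)-propane-1,2-diol (as cyclic sulfate 2) by double alkylation of vinylogous ester 1. Ring order: five-membered (bought), three-membered, seven-membered.

Key step: step 4

Remark: explanations use guaiane locants (ring A = C1–C5 with C3=O and C4=C5; seven-membered ring = C1, C5–C10; C11 = carbinol carbon; C14, C15 = methyls on C10, C4); compound names use azulene locants.
Assumption: the C1 epimer with C2 trans to the C10 methyl (the natural one) is the thermodynamically favoured epimer of the 4-en-3-one; compounds 1, 2 and 6 are taken as purchasable.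

Step 1
Reactants: 1 3-ethoxy-2-methylcyclopent-2-en-1-one; 2 (4R)-4-methyl-1,3,2-dioxathiolane 2,2-dioxide
Product: 4 (1S,3R)-6-ethoxy-1,5-dimethylspiro[2.4]hept-5-en-4-one, via lithium enolate sulfate 3 (not isolated)
Conditions: LiN(iPr)2 (1.05 equiv), THF, −78 °C; 2, −78 to 0 °C; LiN(iPr)2 (1.1 equiv), −78 °C to rt
Reagents that add atoms: none
Why: Stork–Danheiser-type kinetic α′-deprotonation of the vinylogous ester, SN2 opening of the cyclic sulfate at its CH2 carbon, then a second deprotonation and 3-exo-tet displacement of the secondary sulfate with inversion (enolate double alkylation with a 1,2-cyclic sulfate) should turn the (R)-carbinol carbon into the (S)-configured methyl-bearing cyclopropane carbon (future C10); the spiro carbon is expected mainly with methyl anti to the carbonyl, and its configuration is erased in step 4.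

Step 2
Reactants: 4 (1S,3R)-6-ethoxy-1,5-dimethylspiro[2.4]hept-5-en-4-one
Product: 5 (1S,3R)-6-ethoxy-1,5-dimethyl-4-methylidenespiro[2.4]hept-5-ene
Conditions: Cp2TiMe2 (2.5 equiv), toluene, 70 °C, dark; filtration through basic Al2O3
Reagents that add atoms: dimethyltitanocene Cp2TiMe2, C[Ti](C)(C1C=CC=C1)C1C=CC=C1
Why: Petasis methylenation, in which thermally generated Cp2Ti=CH2 olefinates the ester-like, hindered carbonyl without acid or strong base, so the acid-labile 2-ethoxy diene and the cyclopropane should survive and no stereocentre is touched.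

Step 3
Reactants: 6 ethynyl(dimethyl)phenylsilane
Product: 8 4-[dimethyl(phenyl)silyl]but-3-yn-2-one, via lithium acetylide 7 (not isolated)
Conditions: n-BuLi (1.0 equiv), THF, −78 °C; cannulation into Ac2O (3 equiv), THF, −78 °C
Reagents that add atoms: acetic anhydride, CC(=O)OC(C)=O
Why: Acylation of a lithium acetylide by inverse addition to excess anhydride should stop at the ynone because the product never meets excess acetylide.

Step 4
Reactants: 5 (1S,3R)-6-ethoxy-1,5-dimethyl-4-methylidenespiro[2.4]hept-5-ene; 8 4-[dimethyl(phenyl)silyl]but-3-yn-2-one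
Product: 9 1-[(8S)-6-[dimethyl(phenyl)silyl]-2-ethoxy-3,8-dimethyl-1,4,7,8-tetrahydroazulen-5-yl]ethan-1-one
Conditions: [Rh(CO)2Cl]2 (5 mol %), ClCH2CH2Cl, 60–80 °C, 0.1 M; crude product filtered through basic Al2O3 and used directly
Reagents that add atoms: none
Why: Monovalent rhodium should bind the exocyclic C5=C6 alkene of 5 and insert into the less hindered C1–C9 cyclopropane bond to give a σ,π-allyl rhodacyclohexene, after which alkyne 8 inserts at the CH2 allyl terminus (C6–C7 bond) and C(sp2)–C(sp3) reductive elimination from the eight-membered rhodacycle forms C8–C9. The closest known reaction type is the rhodium-catalysed intermolecular (5+2) cycloaddition of vinylcyclopropanes with alkynes, silyl ynones included. The seven-membered ring is closed in a two-bond (5+2) annulation mode, and opening of the three-membered ring converts the spiro[2.4] skeleton into the fused bicyclo[5.3.0] skeleton with a C1=C5 double bond at the ring fusion. No stereocentre is created: the C10 methyl centre is carried over unchanged because none of its bonds is broken, and the spiro centre becomes sp2, so both spiro epimers of 5 converge. The step needs (a) cleavage of C1–C9 rather than C1–C10, which the methyl group on C10 and the choice of [Rh(CO)2Cl]2 should secure, (b) the alkyne orientation with the acetyl-bearing carbon on C6, which the bulky silyl group should secure by staying on the rhodium-bound carbon distal to the first C–C bond, helped by the preference of acyl groups for the proximal position, and (c) reaction at the vinylcyclopropane only, which the s-trans-locked 2-ethoxy diene secures because it can neither chelate rhodium nor act as a 4π partner while the spiro ring holds the vinylcyclopropane s-cis.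

Step 5
Reactants: 9 1-[(8S)-6-[dimethyl(phenyl)silyl]-2-ethoxy-3,8-dimethyl-1,4,7,8-tetrahydroazulen-5-yl]ethan-1-one
Product: 11 (8S,8aR)-6-[dimethyl(phenyl)silyl]-5-(2-hydroxypropan-2-yl)-3,8-dimethyl-4,7,8,8a-tetrahydroazulen-2(1H)-one, via carbinol dienol ether 10 (not isolated)
Conditions: MeLi, CeCl3, THF, −78 °C; 1 M HCl, THF, 0 °C; DBU (0.2 equiv), CH2Cl2, rt
Reagents that add atoms: methyllithium, [Li]C; water, O
Why: Organocerium 1,2-addition to the hindered, enolisable β-silyl enone should give the tertiary alkoxide without conjugate addition, dilute acid then protonates the 2-ethoxycyclopentadiene at C1 (vinylogous enol ether hydrolysis) to unveil the C4=C5 enone, and DBU equilibrates C1 through the dienolate to the more stable epimer with C2 trans to the C10 methyl (1R).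

Step 6
Reactants: 11 (8S,8aR)-6-[dimethyl(phenyl)silyl]-5-(2-hydroxypropan-2-yl)-3,8-dimethyl-4,7,8,8a-tetrahydroazulen-2(1H)-one
Product: 12 (5R,6R,8S,8aR)-6-[dimethyl(phenyl)silyl]-5-(2-hydroxypropan-2-yl)-3,8-dimethyl-4,5,6,7,8,8a-hexahydroazulen-2(1H)-one
Conditions: [Ir(cod)(PCy3)(py)]PF6 (10 mol %), H2 (20 bar), CH2Cl2, rt
Reagents that add atoms: none
Why: Hydroxyl-directed hydrogenation with a cationic iridium catalyst should deliver both hydrogens syn to the tetrasubstituted C7=C8 alkene, fixing the C8 silyl group cis to the C7 side chain, and addition from the face opposite to the C10 methyl is expected to put both on the methyl face; the tetrasubstituted enone alkene has no directing group and should persist.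

Step 7
Reactants: 12 (5R,6R,8S,8aR)-6-[dimethyl(phenyl)silyl]-5-(2-hydroxypropan-2-yl)-3,8-dimethyl-4,5,6,7,8,8a-hexahydroazulen-2(1H)-one
Product: 14 (5S,6R,8S,8aR)-6-hydroxy-5-(2-hydroxypropan-2-yl)-3,8-dimethyl-4,5,6,7,8,8a-hexahydroazulen-2(1H)-one, via oxasilolane 13 (not isolated)
Conditions: KBr, AcOOH, NaOAc, AcOH, 0 °C to rt
Reagents that add atoms: peracetic acid, CC(=O)OO
Why: Fleming–Tamao oxidation, in which ipso-bromodesilylation removes the phenyl group, the neighbouring tertiary hydroxyl captures silicon as oxasilolane 13 and the peracid-induced shift of C8 from silicon to oxygen proceeds with retention, so the cis relationship from step 6 becomes the cis-8,11-diol (the C5 label changes from R to S only because silicon outranks oxygen in the CIP rules).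

Step 8
Reactants: 14 (5S,6R,8S,8aR)-6-hydroxy-5-(2-hydroxypropan-2-yl)-3,8-dimethyl-4,5,6,7,8,8a-hexahydroazulen-2(1H)-one
Product: 15 (5S,6R,8S,8aR)-5-(2-hydroxypropan-2-yl)-3,8-dimethyl-2-oxo-1,2,4,5,6,7,8,8a-octahydroazulen-6-yl propanoate
Conditions: (EtCO)2O (1.2 equiv), DMAP (5 mol %), pyridine, CH2Cl2, 0 °C
Reagents that add atoms: propanoic anhydride, CCC(=O)OC(=O)CC
Why: DMAP-catalysed acylation at low temperature should discriminate the secondary C8 hydroxyl from the hindered tertiary C11 hydroxyl.

Step 9
Reactants: 15 (5S,6R,8S,8aR)-5-(2-hydroxypropan-2-yl)-3,8-dimethyl-2-oxo-1,2,4,5,6,7,8,8a-octahydroazulen-6-yl propanoate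
Product: 16 (5S,6R,8S,8aR)-5-(2-acetoxypropan-2-yl)-3,8-dimethyl-2-oxo-1,2,4,5,6,7,8,8a-octahydroazulen-6-yl propanoate
Conditions: Ac2O, DMAP (1 equiv), Et3N, CH2Cl2, 40 °C
Reagents that add atoms: acetic anhydride, CC(=O)OC(C)=O
Why: Nucleophilic catalysis by DMAP (acylpyridinium) should acetylate the tertiary alcohol, while migration of the propanoyl group from O8 to O11 would be uphill and no stereocentre is involved.

**Compound list**
1 | 3-ethoxy-2-methylcyclopent-2-en-1-one | CCOC1=C(C)C(=O)CC1 | starting material
2 | (4R)-4-methyl-1,3,2-dioxathiolane 2,2-dioxide | C[C@@H]1COS(=O)(=O)O1 | starting material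
3 | dilithium salt of the C5 enolate of 3-ethoxy-2-methyl-5-[(2R)-2-(sulfonatooxy)propyl]cyclopent-2-en-1-one | CCOC1=C(C)C([O-])=C(C1)C[C@@H](C)OS(=O)(=O)[O-].[Li+].[Li+] | intermediate (not isolated)
4 | (1S,3R)-6-ethoxy-1,5-dimethylspiro[2.4]hept-5-en-4-one | CCOC1=C(C)C(=O)[C@@]2(C1)C[C@@H]2C | intermediate
5 | (1S,3R)-6-ethoxy-1,5-dimethyl-4-methylidenespiro[2.4]hept-5-ene | CCOC1=C(C)C(=C)[C@@]2(C1)C[C@@H]2C | intermediate
6 | ethynyl(dimethyl)phenylsilane | C#C[Si](C)(C)c1ccccc1 | starting material
7 | lithium [dimethyl(phenyl)silyl]acetylide | [Li]C#C[Si](C)(C)c1ccccc1 | intermediate (not isolated)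
8 | 4-[dimethyl(phenyl)silyl]but-3-yn-2-one | CC(=O)C#C[Si](C)(C)c1ccccc1 | intermediate
9 | 1-[(8S)-6-[dimethyl(phenyl)silyl]-2-ethoxy-3,8-dimethyl-1,4,7,8-tetrahydroazulen-5-yl]ethan-1-one | CCOC1=C(C)C2=C(C1)[C@@H](C)CC([Si](C)(C)c3ccccc3)=C(C(C)=O)C2 | intermediate
10 | 2-[(8S)-6-[dimethyl(phenyl)silyl]-2-ethoxy-3,8-dimethyl-1,4,7,8-tetrahydroazulen-5-yl]propan-2-ol (formed as its metal alkoxide) | CCOC1=C(C)C2=C(C1)[C@@H](C)CC([Si](C)(C)c3ccccc3)=C(C(C)(C)O)C2 | intermediate (not isolated)
11 | (8S,8aR)-6-[dimethyl(phenyl)silyl]-5-(2-hydroxypropan-2-yl)-3,8-dimethyl-4,7,8,8a-tetrahydroazulen-2(1H)-one | C[Si](C)(c3ccccc3)C1=C(C(C)(C)O)CC2=C(C)C(=O)C[C@@H]2[C@@H](C)C1 | intermediate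
12 | (5R,6R,8S,8aR)-6-[dimethyl(phenyl)silyl]-5-(2-hydroxypropan-2-yl)-3,8-dimethyl-4,5,6,7,8,8a-hexahydroazulen-2(1H)-one | C[Si](C)(c3ccccc3)[C@@H]1C[C@H](C)[C@H]2CC(=O)C(C)=C2C[C@@H]1C(C)(C)O | intermediate
13 | cis-fused 2,2-dimethyl-1,2-oxasilolane that links C8 (through silicon) to O11 of 12 after loss of the phenyl group | C[Si]3(C)[C@@H]1C[C@H](C)[C@H]2CC(=O)C(C)=C2C[C@@H]1C(C)(C)O3 | intermediate (not isolated)
14 | (5S,6R,8S,8aR)-6-hydroxy-5-(2-hydroxypropan-2-yl)-3,8-dimethyl-4,5,6,7,8,8a-hexahydroazulen-2(1H)-one | O[C@@H]1C[C@H](C)[C@H]2CC(=O)C(C)=C2C[C@@H]1C(C)(C)O | intermediate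
15 | (5S,6R,8S,8aR)-5-(2-hydroxypropan-2-yl)-3,8-dimethyl-2-oxo-1,2,4,5,6,7,8,8a-octahydroazulen-6-yl propanoate | CCC(=O)O[C@@H]1C[C@H](C)[C@H]2CC(=O)C(C)=C2C[C@@H]1C(C)(C)O | intermediate
16 | (5S,6R,8S,8aR)-5-(2-acetoxypropan-2-yl)-3,8-dimethyl-2-oxo-1,2,4,5,6,7,8,8a-octahydroazulen-6-yl propanoate | CCC(=O)O[C@@H]1C[C@H](C)[C@H]2CC(=O)C(C)=C2C[C@@H]1C(C)(C)OC(C)=O | target

**Step count and risks**
Total step count: 9. Longest linear sequence: 8 steps (1, 2, 4, 5, 6, 7, 8, 9).

Steps most likely to fail:

1. Step 4. Insertion of the doubly substituted, hindered alkyne 8 into the rhodacycle may be too slow, so that rhodium-induced isomerisation or decomposition of the acid-labile diene 5 takes over, or the alkyne may be incorporated without orientational control. The fallback sets out from 5 and drops silicon. The unhindered terminal alkyne but-3-yn-2-one would be used in the same kind of cycloaddition, where only the acyl group directs the orientation, to give 1-[(8S)-2-ethoxy-3,8-dimethyl-1,4,7,8-tetrahydroazulen-5-yl]ethan-1-one F1. Treatment with MeLi/CeCl3, then dilute acid and DBU as in step 5, would give (8S,8aR)-5-(2-hydroxypropan-2-yl)-3,8-dimethyl-4,7,8,8a-tetrahydroazulen-2(1H)-one F2. Shi epoxidation of the electron-rich C7=C8 alkene (fructose-derived ketone catalyst or its enantiomer, KHSO5, buffered MeCN), with the catalyst enantiomer chosen to deliver oxygen to the face of the C10 methyl, would give (1R,10S)-7,8-epoxy-11-hydroxyguai-4-en-3-one F3. Reductive opening with trivalent titanium (Cp2TiCl from Cp2TiCl2 and Mn, H2O as hydrogen-atom donor, THF) should cleave the tertiary C7–O bond and deliver hydrogen anti to the C8 titanoxy group, so the route is rejoined at diol 14.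

2. Step 6. The crowded tetrasubstituted vinylsilane may fail to bind iridium, or hydrogen may be delivered to the face syn to the C10 methyl. The fallback sets out from 11. Hydroxyl-assisted protodesilylation (Bu4NF, DMSO, 80 °C; 1,4-shift of silicon to the cis-disposed tertiary alkoxide) would give the dienone carbinol F2. From there the reagent-controlled Shi epoxidation to epoxy alcohol F3 and the trivalent-titanium opening described above set C8 and C7 independently of the ring bias, and the route is rejoined at diol 14.

3. Step 1. O-alkylation of the enolate, or sluggish displacement of the secondary sulfate monoanion with competing elimination, may prevent ring closure. The fallback sets out from 1 and builds the cyclopropane stepwise. The lithium enolate (LiN(iPr)2, THF, −78 °C) would be alkylated with (R)-2-methyloxirane in the presence of BF3·OEt2 to give 3-ethoxy-5-[(2R)-2-hydroxypropyl]-2-methylcyclopent-2-en-1-one F4. Mesylation (MsCl, Et3N, CH2Cl2, 0 °C) would give (2R)-1-(4-ethoxy-3-methyl-2-oxocyclopent-3-en-1-yl)propan-2-yl methanesulfonate F5. KOtBu in THF at 0 °C should then close the ring by 3-exo-tet displacement with inversion, and the route is rejoined at spiro ketone 4.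

Further compounds
F1 | step 4 | 1-[(8S)-2-ethoxy-3,8-dimethyl-1,4,7,8-tetrahydroazulen-5-yl]ethan-1-one | CCOC1=C(C)C2=C(C1)[C@@H](C)CC=C(C(C)=O)C2
F2 | step 4 | (8S,8aR)-5-(2-hydroxypropan-2-yl)-3,8-dimethyl-4,7,8,8a-tetrahydroazulen-2(1H)-one | C1=C(C(C)(C)O)CC2=C(C)C(=O)C[C@@H]2[C@@H](C)C1
F3 | step 4 | (1R,10S)-7,8-epoxy-11-hydroxyguai-4-en-3-one, oxirane oxygen cis to the C10 methyl | O1[C@@H]2C[C@H](C)[C@H]3CC(=O)C(C)=C3C[C@]12C(C)(C)O
F0 | step 6 | none | none
F4 | step 1 | 3-ethoxy-5-[(2R)-2-hydroxypropyl]-2-methylcyclopent-2-en-1-one (both C5 epimers, planarised on enolisation) | CCOC1=C(C)C(=O)C(C1)C[C@@H](C)O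
F5 | step 1 | (2R)-1-(4-ethoxy-3-methyl-2-oxocyclopent-3-en-1-yl)propan-2-yl methanesulfonate (both ring epimers) | CCOC1=C(C)C(=O)C(C1)C[C@@H](C)OS(C)(=O)=O
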